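## Retrosynthetic overview
1. The target (24) is built from the aryl–CH2–C9 bond. Hindered α-quaternary aldehyde 17 is coupled to tetramethoxyphenyl-lithium, deoxygenated and oxidised to a quinone. The OH/OMe pattern is then set by hydrolysis and selective O-methylation (23 → 24).
2. Aldehyde 17 comes from C4 ketone methylenation and from a CH2OTBDPS group that masks C11. A temporary allylic C6–OH directs the hydrogenation that sets the C8 methyl, and it is removed afterwards.
3. The cis-decalin core (7) comes from one Diels–Alder reaction between 2-methylcyclohexenone (ring A: C5 quaternary, C10–H, cis fusion) and a tetrasubstituted diene (ring B closes here and sets quaternary C9). This is the proposed new step.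
4. Diene 5 comes from methyl vinyl ketone by HWE olefination, DIBAL reduction and silylation. Ring A is commercial; ring B is formed in Step 4.

Assumption: the target is the (5R,8R,9R,10S) cis-fused avarane-type hydroxy-methoxyquinone as drawn (avarane numbering). The Diels–Alder catalyst enantiomer is whichever gives the series shown, and the E/Z diene isomers are separated.

## Route

**Step 1**
Reactants: 1 methyl vinyl ketone; 2 triethyl 2-phosphonopropionate
Product: 3 ethyl (2E)-2,3-dimethylpenta-2,4-dienoate
Conditions: NaH, THF, 0 °C → 25 °C; separate E/Z (about 4:1) by chromatography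
Reagents that add atoms: none
Why: Horner–Wadsworth–Emmons olefination of the ketone gives mainly the isomer with the ester trans to the larger vinyl group; no sp3 stereocentre forms.

**Step 2**
Reactants: 3
Product: 4 (2E)-2,3-dimethylpenta-2,4-dien-1-ol
Conditions: DIBAL-H (2.5 equiv), CH2Cl2, −78 °C
Reagents that add atoms: none
Why: DIBAL reduction of the ester to the allylic alcohol keeps the tetrasubstituted alkene geometry.

**Step 3**
Reactants: 4
Product: 5 (2E)-2,3-dimethylpenta-2,4-dienyl tert-butyldiphenylsilyl ether
Conditions: TBDPSCl, imidazole, DMF, 25 °C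
Reagents that add atoms: TBDPSCl, CC(C)(C)[Si](Cl)(c1ccccc1)c1ccccc1
Why: Silylation gives a robust protected C11 oxygen that survives all later acid, base and radical steps.

**Step 4**
Reactants: 5 diene; 6 2-methylcyclohex-2-en-1-one
Product: 7 cis-fused decalone (C4 ketone; C5-Me and C10-H cis; C9 quaternary with Me up and CH2OTBDPS down; C7=C8(Me); stereocentres as in the target)
Conditions: 6 (1 equiv), 5 (3 equiv), chiral cationic oxazaborolidinium·Tf2N⁻ (from diphenylprolinol, o-tolylboronic acid, Tf2NH; 20 mol%), CH2Cl2, −20 → 25 °C, 48 h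
Reagents that add atoms: none
Why: Proposed new method: Lewis-acid-catalysed Diels–Alder of a 2-substituted cyclic enone with a tetrasubstituted diene, forming the C9–C10 and C5–C6 bonds and three stereocentres at once. The closest known reactions are Corey–Ryu oxazaborolidinium Diels–Alder of α-substituted enals and Lewis-acid Diels–Alder of 2-methylcyclohexenone. The cyclic dienophile makes the ring fusion cis (C5-Me and H10 on the same face). The α-methyl substituent should favour an exo TS with the E-diene, which puts the inside methyl cis to ring A, so C9-Me is up and CH2OTBDPS is down. The C8 methyl on the diene and the reluctance to form vicinal quaternary centres (C5/C9) should favour the C9–C10/C5–C6 regiochemistry. The catalyst sets absolute configuration.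

**Step 5**
Reactants: 7
Product: 8 C4 ethylene ketal of 7
Conditions: TMSOCH2CH2OTMS, TMSOTf (cat.), CH2Cl2, −78 → 0 °C
Reagents that add atoms: 1,2-bis(trimethylsilyloxy)ethane, C[Si](C)(C)OCCO[Si](C)(C)C
Why: Noyori ketalisation protects the hindered C4 ketone from the later reduction and hydride steps; no stereocentre changes.

**Step 6**
Reactants: 8
Product: 9 C6 enone (O=C6–C7H=C8(Me)), ketal retained
Conditions: Pd(OH)2/C (20 mol%), K2CO3, t-BuOOH, CH2Cl2, 25 °C
Reagents that add atoms: tert-butyl hydroperoxide, CC(C)(C)OO
Why: Allylic C–H oxidation is regioselective for the only allylic CH2 (C6), because C9 is quaternary. This installs the oxygen that will direct the C8 hydrogenation.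

**Step 7**
Reactants: 9
Product: 10 allylic alcohol with C6–OH on the up face (syn to ring A)
Conditions: NaBH4, CeCl3·7H2O, MeOH, −20 °C
Reagents that add atoms: none
Why: Luche 1,2-reduction delivers hydride axially from the open convex (down) face, anti to the axial ring-A carbon, so the OH ends up up; this sets the temporary C6 stereocentre.

**Step 8**
Reactants: 10
Product: 11 saturated alcohol, C8-Me down and H up, C6–OH up
Conditions: [Ir(cod)(PCy3)(py)]PF6 (5 mol%), H2 (1 atm), CH2Cl2, 25 °C
Reagents that add atoms: none
Why: Crabtree hydroxyl-directed hydrogenation puts both H atoms on the alkene from the face bearing the OH (up), so C8 gets H up and Me down, cis to the C9 CH2OTBDPS as required. The ketal and silyl ether are untouched.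

**Step 9**
Reactants: 11
Product: 12 C6 methyl xanthate
Conditions: NaH, imidazole (cat.), THF, 0 °C; CS2; then MeI
Reagents that add atoms: carbon disulfide, S=C=S; iodomethane, CI
Why: The secondary alcohol is converted to a Barton–McCombie xanthate; stereochemistry is unchanged.

**Step 10**
Reactants: 12
Product: 13 C6-deoxygenated ketal
Conditions: n-Bu3SnH, AIBN, toluene, 110 °C
Reagents that add atoms: none
Why: Barton–McCombie radical deoxygenation removes the temporary C6 stereocentre, leaving C8 and the others untouched.

**Step 11**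
Reactants: 13
Product: 14 C4 ketone
Conditions: PPTS, acetone/H2O (10:1), 65 °C
Reagents that add atoms: water, O
Why: Acid-catalysed ketal hydrolysis; TBDPS survives. C10–H is not α to the carbonyl, so nothing epimerises.

**Step 12**
Reactants: 14
Product: 15 exocyclic methylene (C4=CH2) silyl ether
Conditions: Ph3PCH3Br, KOt-Bu, toluene, 80 °C
Reagents that add atoms: methylenetriphenylphosphorane, C=P(c1ccccc1)(c1ccccc1)c1ccccc1
Why: Wittig methylenation of the neopentyl ketone; C5 is quaternary, so the adjacent stereocentres cannot epimerise.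

**Step 13**
Reactants: 15
Product: 16 primary alcohol (C11–OH)
Conditions: TBAF, THF, 50 °C
Reagents that add atoms: none
Why: Fluoride cleaves the silyl ether without touching the alkene.

**Step 14**
Reactants: 16
Product: 17 aldehyde (C9–CHO)
Conditions: Dess–Martin periodinane, NaHCO3, CH2Cl2, 0 → 25 °C
Reagents that add atoms: none
Why: Mild oxidation of the neopentyl alcohol to an α-quaternary aldehyde, which cannot epimerise.

**Step 15**
Reactants: 17; 18 1,2,4,5-tetramethoxybenzene
Product: 19 diaryl-type carbinol (C11–OH, epimeric mixture, removed later)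
Conditions: 18, n-BuLi, THF, 0 °C, 1 h; then 17, −78 → 25 °C
Reagents that add atoms: none
Why: Directed ortho-lithiation of 18 gives the aryl-lithium flanked by two OMe groups, which adds 1,2 to the aldehyde; the new carbinol centre is destroyed in the next two steps.

**Step 16**
Reactants: 19
Product: 20 thiocarbonylimidazolide of 19
Conditions: TCDI, DMAP, ClCH2CH2Cl, 80 °C
Reagents that add atoms: 1,1′-thiocarbonyldiimidazole, S=C(n1ccnc1)n1ccnc1
Why: The hindered benzylic alcohol is activated for radical deoxygenation.

**Step 17**
Reactants: 20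
Product: 21 aryl-CH2 compound
Conditions: n-Bu3SnH, AIBN, toluene, 110 °C
Reagents that add atoms: none
Why: Barton–McCombie deoxygenation via a stabilised benzylic radical (no neophyl-type rearrangement) gives the ArCH2–C9 linkage.

**Step 18**
Reactants: 21
Product: 22 3-alkyl-2,5-dimethoxy-1,4-benzoquinone
Conditions: CAN (4 equiv), MeCN/H2O (3:1), 0 °C, 10 min
Reagents that add atoms: water, O
Why: CAN oxidative demethylation of the para-dimethoxy pair gives the quinone. The arene is mirror-symmetric, so both para pairs give the same quinone.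

**Step 19**
Reactants: 22
Product: 23 3-alkyl-2,5-dihydroxy-1,4-benzoquinone
Conditions: KOH, MeOH/H2O/THF, 70 °C; then HCl
Reagents that add atoms: potassium hydroxide, [K+].[OH-]
Why: Addition–elimination hydrolysis of both vinylogous esters; the exocyclic alkene is base-stable.

**Step 20**
Reactants: 23
Product: 24 target
Conditions: TMSCHN2 (1.1 equiv), MeOH/benzene, 0 → 25 °C
Reagents that add atoms: (trimethylsilyl)diazomethane, C[Si](C)(C)C=[N+]=[N-]
Why: Selective O-methylation of the more acidic, less hindered 5-OH (remote from the neopentyl group) leaves the 2-OH free, as in 5-O-methylembelin-type quinones; this is a chemoselective O-alkylation of a vinylogous acid.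

## Compound list
1 | methyl vinyl ketone | C=CC(C)=O | starting material
2 | triethyl 2-phosphonopropionate | CCOC(=O)C(C)P(=O)(OCC)OCC | starting material
3 | ethyl (2E)-2,3-dimethylpenta-2,4-dienoate | C=C/C(C)=C(C)/C(=O)OCC | intermediate
4 | (2E)-2,3-dimethylpenta-2,4-dien-1-ol | C=C/C(C)=C(C)/CO | intermediate
5 | (2E)-2,3-dimethylpenta-2,4-dienyl TBDPS ether | C=C/C(C)=C(C)/CO[Si](c1ccccc1)(c1ccccc1)C(C)(C)C | intermediate
6 | 2-methylcyclohex-2-en-1-one | CC1=CCCCC1=O | starting material
7 | cis-decalone, C4 ketone, C7=C8(Me), C9 CH2OTBDPS | O=C1CCC[C@H]2[C@](C)(CO[Si](c3ccccc3)(c3ccccc3)C(C)(C)C)C(C)=CC[C@@]12C | intermediate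
8 | C4 ethylene ketal of 7 | C14(OCCO4)CCC[C@H]2[C@](C)(CO[Si](c3ccccc3)(c3ccccc3)C(C)(C)C)C(C)=CC[C@@]12C | intermediate
9 | C6 enone | C14(OCCO4)CCC[C@H]2[C@](C)(CO[Si](c3ccccc3)(c3ccccc3)C(C)(C)C)C(C)=CC(=O)[C@@]12C | intermediate
10 | C6-OH allylic alcohol (OH up) | C14(OCCO4)CCC[C@H]2[C@](C)(CO[Si](c3ccccc3)(c3ccccc3)C(C)(C)C)C(C)=C[C@@H](O)[C@@]12C | intermediate
11 | hydrogenated alcohol (8-Me down) | C14(OCCO4)CCC[C@H]2[C@](C)(CO[Si](c3ccccc3)(c3ccccc3)C(C)(C)C)[C@H](C)C[C@@H](O)[C@@]12C | intermediate
12 | C6 methyl xanthate | C14(OCCO4)CCC[C@H]2[C@](C)(CO[Si](c3ccccc3)(c3ccccc3)C(C)(C)C)[C@H](C)C[C@@H](OC(=S)SC)[C@@]12C | intermediate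
13 | deoxygenated ketal | C14(OCCO4)CCC[C@H]2[C@](C)(CO[Si](c3ccccc3)(c3ccccc3)C(C)(C)C)[C@H](C)CC[C@@]12C | intermediate
14 | C4 ketone silyl ether | O=C1CCC[C@H]2[C@](C)(CO[Si](c3ccccc3)(c3ccccc3)C(C)(C)C)[C@H](C)CC[C@@]12C | intermediate
15 | exocyclic methylene silyl ether | C=C1CCC[C@H]2[C@](C)(CO[Si](c3ccccc3)(c3ccccc3)C(C)(C)C)[C@H](C)CC[C@@]12C | intermediate
16 | primary alcohol | C=C1CCC[C@H]2[C@](C)(CO)[C@H](C)CC[C@@]12C | intermediate
17 | aldehyde | C=C1CCC[C@H]2[C@](C)(C=O)[C@H](C)CC[C@@]12C | intermediate
18 | 1,2,4,5-tetramethoxybenzene | COc1cc(OC)c(OC)cc1OC | starting material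
19 | carbinol (C11 epimer mixture, stereo at C11 undefined) | C=C1CCC[C@H]2[C@](C)(C(O)c3c(OC)c(OC)cc(OC)c3OC)[C@H](C)CC[C@@]12C | intermediate
20 | thiocarbonylimidazolide | C=C1CCC[C@H]2[C@](C)(C(OC(=S)n4ccnc4)c3c(OC)c(OC)cc(OC)c3OC)[C@H](C)CC[C@@]12C | intermediate
21 | aryl-CH2 compound | C=C1CCC[C@H]2[C@](C)(Cc3c(OC)c(OC)cc(OC)c3OC)[C@H](C)CC[C@@]12C | intermediate
22 | 2,5-dimethoxyquinone | C=C1CCC[C@H]2[C@](C)(CC3=C(OC)C(=O)C=C(OC)C3=O)[C@H](C)CC[C@@]12C | intermediate
23 | 2,5-dihydroxyquinone | C=C1CCC[C@H]2[C@](C)(CC3=C(O)C(=O)C=C(O)C3=O)[C@H](C)CC[C@@]12C | intermediate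
24 | target (CID71726091) | C=C1CCC[C@H]2[C@](C)(CC3=C(O)C(=O)C=C(OC)C3=O)[C@H](C)CC[C@@]12C | target

## Totals
Total steps: 20. Longest linear sequence: 20 (methyl vinyl ketone → 24), since 6 and 18 are commercial.

## Three steps most likely to fail
1. **Step 4 (the proposed new Diels–Alder).** Risks are low reactivity, wrong regiochemistry (vicinal quaternary C5/C9) and endo/exo or ee erosion.
   - Fallback (known chemistry, different approach): Robinson annulation of 2-methylcyclohexane-1,3-dione with ethyl vinyl ketone to the 9-methyl enone, C4 ketalisation, and Pd/C–H2–KOH cis-hydrogenation (5β-steroid precedent). Then install C9-CH2OH from the convex face via a thermodynamic silyl enol ether and Kobayashi aqueous-formaldehyde aldol, and set C8 by enol triflate/Me coupling plus directed hydrogenation, converging on compound 13.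
2. **Steps 7–8 (Luche/Crabtree control of C6-OH and C8).** The wrong C6-OH epimer would deliver H to the wrong face, giving the 8-epimer.
   - Fallback: use the C8-H diene (from 4-methyl-2(5H)-furanone), oxidise to the C6 enone, then add Me2CuLi/TMSCl kinetically anti to the pseudo-axial C9 methyl, and remove the C6 ketone by tosylhydrazone reduction.
3. **Steps 19–20 (hydroxyl/methoxy differentiation).** Incomplete hydrolysis of the hindered 2-OMe, or poor selectivity in mono-methylation.
   - Fallback: skip steps 15–20. Prepare 2-hydroxy-5-methoxy-1,4-benzoquinone by mono-hydrolysis of commercial 2,5-dimethoxybenzoquinone, and couple it with aldehyde 17 by reductive Knoevenagel alkylation (Hantzsch ester, L-proline; known for 3-alkyl-lawsones). The quinone's nucleophilic C3 fixes the regiochemistry.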